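**Retrosynthetic overview**
1. Feature (2H-chromene numbering): the hydroxyl on C7 and the CH2 of the C6 arylacetyl group can be bridged by one extra CH into a γ-pyrone (isoflavone ring C). This masks the C7 oxygen and leaves the C5 oxygen as the only free one. What remains is biochanin A lacking only the pyran ring (O1, C2, C3, C4 on C8a/C4a).
2. Last disconnection: hydroxide deletes isoflavone C2 (ring opening, then retro-Claisen loss of formate). This frees the C7–OH and the CH2 in one operation.
3. Key disconnection: the pyran ring comes from the 1,1-dimethylpropargyl ether on the isoflavone 7-oxygen. The sequence is a [3,3] shift to isoflavone C6 (forms C4–C4a), a 1,5-H shift and an oxa-6π closure (forms O1–C2).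
4. Control: 7-propargyloxychromones shift by preference to C8, so C8 carries iodine during the key step. The 5-oxygen is methylated first because a 5,7-dialkoxy pattern steers iodination to C8, and the iodine is removed before the ring opening.
5. Ring order: rings A, B and C come with biochanin A, the pyran ring (ring D) closes in step 4, and ring C is opened in step 6.

Key step: step 4

Remark on numbering: compounds that contain ring C are numbered as isoflavones. Isoflavone C5, C6, C7, C8, C8a and C4a become C5, C4a, C8a, C8, C7 and C6 of the target chromene. The target has no stereocentre, so no stereocontrol is needed.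

**Step 1**
Reactants: 1 biochanin A; 2 3-chloro-3-methylbut-1-yne
Product: 3 5-hydroxy-3-(4-methoxyphenyl)-7-[(2-methylbut-3-yn-2-yl)oxy]-4H-chromen-4-one
Conditions: 2 (2.5 equiv), K2CO3 (2 equiv), KI (0.2 equiv), CuI (0.1 equiv), acetone, 55 °C, Ar
Reagents that add atoms: 3-chloro-3-methylbut-1-yne, CC(C)(Cl)C#C
Why: This is a copper-catalysed propargylic etherification (a Williamson-type O-alkylation through a copper acetylide that ionises to a copper allenylidene) in which K2CO3 deprotonates only the acidic 7-OH, the 5-OH stays locked in a hydrogen bond to the C4 carbonyl, and 55 °C lies well below the onset of the sigmatropic shift.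

**Step 2**
Reactants: 3 the 7-ether; 4 dimethyl sulfate
Product: 5 5-methoxy-3-(4-methoxyphenyl)-7-[(2-methylbut-3-yn-2-yl)oxy]-4H-chromen-4-one
Conditions: Me2SO4 (3 equiv), K2CO3 (5 equiv), acetone, reflux; aq. NH3 quench
Reagents that add atoms: dimethyl sulfate, COS(=O)(=O)OC
Why: This is a Williamson O-methylation of a chelated peri-hydroxyl under forcing carbonate conditions, the usual access to 5-O-methyl isoflavones, in which ring C holds the other ortho oxygen (O1) so that only the 5-oxygen can react, and the tertiary ether, the alkyne C–H and the pyrone are inert to anhydrous K2CO3.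

**Step 3**
Reactants: 5 the 5-O-methyl ether; 6 N-iodosuccinimide
Product: 7 8-iodo-5-methoxy-3-(4-methoxyphenyl)-7-[(2-methylbut-3-yn-2-yl)oxy]-4H-chromen-4-one
Conditions: NIS (1.1 equiv), DMF, 25 to 50 °C, dark
Reagents that add atoms: N-iodosuccinimide, O=C1CCC(=O)N1I
Why: In this neutral electrophilic aromatic iodination, 5,7-dialkoxy(iso)flavones react at C8 (para to the 5-OMe group, with only the ring oxygen as second neighbour), while C6 is buried between OMe and the tertiary alkoxy group, ring B is much less activated, and NIS does not iodinate a terminal alkyne without a silver salt or a base.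

**Step 4**
Reactants: 7 the 8-iodo propargyl ether
Product: 11 10-iodo-5-methoxy-7-(4-methoxyphenyl)-2,2-dimethyl-2H,6H-pyrano[3,2-g]chromen-6-one, via allenyl dienone 8 (not isolated), via allenylphenol 9 (not isolated), via ortho-quinone methide 10 (not isolated)
Conditions: 1,2-dichlorobenzene (0.05 M, degassed), 180 °C, Ar, dark
Reagents that add atoms: none
Why: This is the aryl propargyl ether Claisen cascade (the thermal 2,2-dimethylchromene synthesis), in which a [3,3] shift breaks the O–CMe2 bond and joins the alkyne terminus to isoflavone C6 (C4–C4a of the target) to give allenyl dienone 8, which enolises to allenylphenol 9. A 1,5-hydrogen shift from the phenolic O–H to the central allene carbon gives the Z-configured ortho-quinone methide 10, and the pyran ring then closes by a thermal disrotatory oxa-6π electrocyclisation in which the 7-oxygen binds the CMe2 terminus (O1–C2 of the target). The closest known cases are the conversions of 7-(1,1-dimethylpropargyloxy)-8-iodocoumarins and -chromones into linear pyrano compounds. The step needs C6 and not C8, yet an unblocked 7-propargyloxychromone shifts mainly to C8 because the dienone formed there keeps the O1–C8a=C4a–C4=O conjugation of the γ-pyrone, and chelated 1-hydroxy-3-propargyloxy-xanthones and -acridones also close largely in the angular sense, so hydrogen-bond fixation by a free 5-OH is not relied on. In 7 the iodine makes a shift to C8 sterically costly and unproductive (that dienone has no hydrogen to lose and can only revert), so C6–H is the only site where rearomatisation can follow, and the non-nucleophilic solvent offers no acceptor for iodine. No stereocentre survives the step.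

**Step 5**
Reactants: 11 the iodo pyranoisoflavone
Product: 12 5-methoxy-7-(4-methoxyphenyl)-2,2-dimethyl-2H,6H-pyrano[3,2-g]chromen-6-one
Conditions: Pd(PPh3)4 (5 mol %), HCO2Na (3 equiv), DMF, 90 °C, Ar
Reagents that add atoms: none
Why: In this palladium-catalysed transfer hydrodehalogenation, zerovalent palladium inserts into the C–I bond, formate replaces iodide and loses CO2, and Ar–H is released by reductive elimination, while the chromene and pyrone double bonds should stay untouched because no heterogeneous hydrogenation catalyst is present.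

**Step 6**
Reactants: 12 the pyranoisoflavone
Product: 14 1-(7-hydroxy-5-methoxy-2,2-dimethyl-2H-chromen-6-yl)-2-(4-methoxyphenyl)ethan-1-one (target), via formyl ketone 13 (not isolated)
Conditions: 10% aq. KOH–EtOH (1:1), reflux, Ar; then 1 M HCl, 0 °C, to pH 3
Reagents that add atoms: none
Why: In this classical alkaline degradation of an isoflavone to its deoxybenzoin, hydroxide adds to C2 (oxa-Michael), ring C opens with loss of the O1 phenoxide to give formyl ketone 13, and a retro-Claisen cleavage at the unhindered formyl group expels C2 as formate, while the doubly ortho-substituted aryl ketone, present as phenoxide and enolate, should resist a second cleavage in dilute base and argon prevents benzylic autoxidation.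

**Compound list**
1 | biochanin A (5,7-dihydroxy-3-(4-methoxyphenyl)-4H-chromen-4-one) | COc1ccc(cc1)-c1coc2cc(O)cc(O)c2c1=O | starting material
2 | 3-chloro-3-methylbut-1-yne | CC(C)(Cl)C#C | starting material
3 | 5-hydroxy-3-(4-methoxyphenyl)-7-[(2-methylbut-3-yn-2-yl)oxy]-4H-chromen-4-one | COc1ccc(cc1)-c1coc2cc(OC(C)(C)C#C)cc(O)c2c1=O | intermediate
4 | dimethyl sulfate | COS(=O)(=O)OC | starting material
5 | 5-methoxy-3-(4-methoxyphenyl)-7-[(2-methylbut-3-yn-2-yl)oxy]-4H-chromen-4-one | COc1ccc(cc1)-c1coc2cc(OC(C)(C)C#C)cc(OC)c2c1=O | intermediate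
6 | N-iodosuccinimide | O=C1CCC(=O)N1I | starting material
7 | 8-iodo-5-methoxy-3-(4-methoxyphenyl)-7-[(2-methylbut-3-yn-2-yl)oxy]-4H-chromen-4-one | COc1ccc(cc1)-c1coc2c(I)c(OC(C)(C)C#C)cc(OC)c2c1=O | intermediate
8 | 8-iodo-5-methoxy-3-(4-methoxyphenyl)-6-(3-methylbuta-1,2-dien-1-yl)-4H-chromene-4,7(6H)-dione (racemic at C6, transient) | COc1ccc(cc1)C1=COC2=C(I)C(=O)C(C=C=C(C)C)C(OC)=C2C1=O | intermediate
9 | 7-hydroxy-8-iodo-5-methoxy-3-(4-methoxyphenyl)-6-(3-methylbuta-1,2-dien-1-yl)-4H-chromen-4-one | COc1ccc(cc1)-c1coc2c(I)c(O)c(C=C=C(C)C)c(OC)c2c1=O | intermediate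
10 | (6Z)-8-iodo-5-methoxy-3-(4-methoxyphenyl)-6-(3-methylbut-2-en-1-ylidene)-4H-chromene-4,7(6H)-dione | COc1ccc(cc1)C1=COC2=C(I)C(=O)/C(=C\C=C(C)C)C(OC)=C2C1=O | intermediate
11 | 10-iodo-5-methoxy-7-(4-methoxyphenyl)-2,2-dimethyl-2H,6H-pyrano[3,2-g]chromen-6-one | COc1ccc(cc1)-c1coc2c(I)c3OC(C)(C)C=Cc3c(OC)c2c1=O | intermediate
12 | 5-methoxy-7-(4-methoxyphenyl)-2,2-dimethyl-2H,6H-pyrano[3,2-g]chromen-6-one | COc1ccc(cc1)-c1coc2cc3OC(C)(C)C=Cc3c(OC)c2c1=O | intermediate
13 | 3-(7-hydroxy-5-methoxy-2,2-dimethyl-2H-chromen-6-yl)-2-(4-methoxyphenyl)-3-oxopropanal (racemic, enolisable, present as its enolate) | COc1ccc(cc1)C(C=O)C(=O)c1c(O)cc2OC(C)(C)C=Cc2c1OC | intermediate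
14 | 1-(7-hydroxy-5-methoxy-2,2-dimethyl-2H-chromen-6-yl)-2-(4-methoxyphenyl)ethan-1-one | COc1ccc(CC(=O)c2c(O)cc3c(c2OC)C=CC(C)(C)O3)cc1 | target

**Total step count:** 6. **Longest linear sequence:** 6 (from biochanin A).

**Steps most likely to fail**

1. **Step 4 (key step).**
   - What may go wrong: the shift may go to the iodine-bearing C8, and iodine may then be lost from the blocked dienone by homolysis or by transfer to adventitious nucleophiles. That would open the way to angular closure. The C6 shift may also be slow, with thermal loss of the tertiary C5 unit by elimination.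
   - Fallback (from 1, back at 12): the pyran ring is built intermolecularly instead of by a sigmatropic shift. Biochanin A 1 is condensed with 3-methylbut-2-enal under Ca(OH)2 in MeOH at room temperature. The calcium phenoxide adds through C6 to the aldehyde, water is lost, and the resulting ortho-quinone methide closes by oxa-6π electrocyclisation. This should give 5-hydroxy-7-(4-methoxyphenyl)-2,2-dimethyl-2H,6H-pyrano[3,2-g]chromen-6-one F1. This base-mediated chromenylation tends to favour the carbon between the chelated and the free hydroxyl of 1,3-dihydroxyaryl ketones. Methylation of F1 with Me2SO4/K2CO3 in refluxing acetone leads to 12.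

2. **Step 3.**
   - What may go wrong: iodination may occur at C6 or on ring B, or the iodonium source may attack the alkyne.
   - Fallback (from 3, back at 14): the blocking group is given up and the natural bias of the shift is used.
   - Heating 3 in 1,2-dichlorobenzene should send the C5 unit mainly to C8 and give the angular isomer 5-hydroxy-3-(4-methoxyphenyl)-8,8-dimethyl-4H,8H-pyrano[2,3-f]chromen-4-one F2.
   - In F2, ring C ties up the oxygen that must become the C5 methoxy group of 14, and the free hydroxyl is the future C7–OH, so the roles of the two oxygens are swapped.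
   - MOMCl/NaH in DMF gives 5-(methoxymethoxy)-3-(4-methoxyphenyl)-8,8-dimethyl-4H,8H-pyrano[2,3-f]chromen-4-one F3.
   - Aqueous-ethanolic KOH opens ring C to 1-[5-hydroxy-7-(methoxymethoxy)-2,2-dimethyl-2H-chromen-6-yl]-2-(4-methoxyphenyl)ethan-1-one F4.
   - Me2SO4/K2CO3 in acetone methylates the liberated hydroxyl to 1-[5-methoxy-7-(methoxymethoxy)-2,2-dimethyl-2H-chromen-6-yl]-2-(4-methoxyphenyl)ethan-1-one F5.
   - Dilute aqueous HCl in THF at 40 °C removes the acetal, which is activated by the neighbouring carbonyl, to give 14.

3. **Step 5.**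
   - What may go wrong: oxidative addition at the doubly ortho-oxygenated C–I bond may be sluggish, or hydride may be transferred to C2=C3 of the pyrone or to the chromene double bond.
   - Fallback (from 11, back at 14): iodine is removed after the ring opening, from a phenol instead of an aryl ether. KOH in aqueous EtOH opens 11 to 1-(7-hydroxy-8-iodo-5-methoxy-2,2-dimethyl-2H-chromen-6-yl)-2-(4-methoxyphenyl)ethan-1-one F6. An ortho-iodophenol of this phloroglucinol type should be reduced by zinc dust in AcOH at room temperature (ipso protonation through the keto tautomer, then reductive loss of iodine). This leads to 14 without any metal hydride.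

**Further compounds**
F1 | step 4 | 5-hydroxy-7-(4-methoxyphenyl)-2,2-dimethyl-2H,6H-pyrano[3,2-g]chromen-6-one | COc1ccc(cc1)-c1coc2cc3OC(C)(C)C=Cc3c(O)c2c1=O
F2 | step 3 | 5-hydroxy-3-(4-methoxyphenyl)-8,8-dimethyl-4H,8H-pyrano[2,3-f]chromen-4-one | COc1ccc(cc1)-c1coc2c3C=CC(C)(C)Oc3cc(O)c2c1=O
F3 | step 3 | 5-(methoxymethoxy)-3-(4-methoxyphenyl)-8,8-dimethyl-4H,8H-pyrano[2,3-f]chromen-4-one | COc1ccc(cc1)-c1coc2c3C=CC(C)(C)Oc3cc(OCOC)c2c1=O
F4 | step 3 | 1-[5-hydroxy-7-(methoxymethoxy)-2,2-dimethyl-2H-chromen-6-yl]-2-(4-methoxyphenyl)ethan-1-one | COc1ccc(CC(=O)c2c(OCOC)cc3OC(C)(C)C=Cc3c2O)cc1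
F5 | step 3 | 1-[5-methoxy-7-(methoxymethoxy)-2,2-dimethyl-2H-chromen-6-yl]-2-(4-methoxyphenyl)ethan-1-one | COc1ccc(CC(=O)c2c(OCOC)cc3OC(C)(C)C=Cc3c2OC)cc1
F6 | step 5 | 1-(7-hydroxy-8-iodo-5-methoxy-2,2-dimethyl-2H-chromen-6-yl)-2-(4-methoxyphenyl)ethan-1-one | COc1ccc(CC(=O)c2c(O)c(I)c3OC(C)(C)C=Cc3c2OC)cc1
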